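## Retrosynthetic overview

1. Idiadione ← its 6,14-diol by a double oxidation, so both conjugation-prone β,γ-enones appear only in the last step.
2. C5–C6 (key fragment union): carbonyl allylation of a citronellol-derived C15 aldehyde with the (E)-allylbarium reagent of a furan-bearing C10 allylic chloride (attack at the CH2 terminus, geometry retained).
3. C13–C14: the same allylbarium tactic joins the citronellol-derived (E)-allylic chloride (E geometry from SeO2 allylic oxidation) with 3-methylbutanal.
4. Furan fragment: 3-bromofuran + oxetane, then E-selective Wittig olefination, reduction and chlorination.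
5. No ring is formed: the furan is bought intact, and the only stereocentre (8S) comes from (S)-citronellol.

Assumption: the two carbinol centres created by the allylations (C6 and C14 of the heptadecane chain, counted from the furan-bearing CH2) are formed and carried as epimer mixtures (RS, drawn without configuration), because both become ketones in the last step.

## Route

Step 1
Reactants: 1 3-bromofuran; 2 oxetane
Product: 4 3-(furan-3-yl)propan-1-ol, via furan-3-yllithium 3 (not isolated)
Conditions: n-BuLi, THF, −78 °C, 30 min; then 2, BF3·OEt2, −78 °C, 1 h; H2O quench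
Reagents that add atoms: none
Why: Bromine–lithium exchange at −78 °C gives the 3-lithiofuran without migration to the 2-position, and this opens BF3-activated oxetane (Lewis-acid-assisted SN2 ring opening) to install the three-carbon hydroxypropyl chain; no stereocentre is formed.

Step 2
Reactants: 4 3-(furan-3-yl)propan-1-ol
Product: 5 3-(furan-3-yl)propanal
Conditions: Dess–Martin periodinane, pyridine, CH2Cl2, 0 °C to rt
Reagents that add atoms: none
Why: Buffered Dess–Martin oxidation stops cleanly at the aldehyde and leaves the acid-sensitive furan untouched.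

Step 3
Reactants: 5 3-(furan-3-yl)propanal; 6 ethyl 2-(triphenylphosphoranylidene)propanoate
Product: 7 ethyl (2E)-5-(furan-3-yl)-2-methylpent-2-enoate
Conditions: CH2Cl2, rt to 40 °C, 16 h
Reagents that add atoms: none
Why: Wittig olefination with the stabilised α-methyl ylide gives the trisubstituted enoate with high E selectivity (typically at least 95:5), which fixes the C3=C4 geometry of the target.

Step 4
Reactants: 7 ethyl (2E)-5-(furan-3-yl)-2-methylpent-2-enoate
Product: 8 (2E)-5-(furan-3-yl)-2-methylpent-2-en-1-ol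
Conditions: i-Bu2AlH (2.5 equiv), CH2Cl2, −78 °C; aq. potassium sodium tartrate
Reagents that add atoms: none
Why: i-Bu2AlH performs a clean 1,2-reduction of the enoate to the allylic alcohol without touching the alkene geometry or the furan.

Step 5
Reactants: 8 (2E)-5-(furan-3-yl)-2-methylpent-2-en-1-ol
Product: 10 3-[(3E)-5-chloro-4-methylpent-3-en-1-yl]furan, via allylic mesylate 9 (not isolated)
Conditions: MsCl, s-collidine, LiCl, DMF, 0 °C
Reagents that add atoms: lithium chloride, [Li+].[Cl-]
Why: In the Collington–Meyers chlorination the mesylate formed in the flask is displaced by chloride in a direct SN2 reaction at 0 °C, so there is no allylic transposition and no E/Z loss.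

Step 6
Reactants: 11 (S)-citronellol, (3S)-3,7-dimethyloct-6-en-1-ol
Product: 12 1-({[(3S)-3,7-dimethyloct-6-en-1-yl]oxy}methyl)-4-methoxybenzene (PMB ether of 11)
Conditions: NaH, 4-methoxybenzyl chloride, tetrabutylammonium iodide (cat.), THF/DMF, 0 °C to rt
Reagents that add atoms: 4-methoxybenzyl chloride, COc1ccc(CCl)cc1
Why: Williamson etherification protects the primary alcohol as an ether that survives organometallic reagents and can later be removed in the presence of a silyl ether; the stereocentre is not involved.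

Step 7
Reactants: 12 PMB ether of (S)-citronellol
Product: 13 (2E,6S)-8-[(4-methoxybenzyl)oxy]-2,6-dimethyloct-2-en-1-ol
Conditions: SeO2 (0.5 equiv), t-BuOOH, salicylic acid (cat.), CH2Cl2, rt
Reagents that add atoms: selenium dioxide, O=[Se]=O (transfers the oxygen); tert-butyl hydroperoxide, CC(C)(C)OO (resupplies it)
Why: The Sharpless SeO2/t-BuOOH allylic oxidation (ene reaction then [2,3]-sigmatropic shift) hydroxylates only the E-methyl group of the trisubstituted alkene, which sets the C11=C12 E geometry and leaves the remote stereocentre untouched.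

Step 8
Reactants: 13 (2E,6S)-8-[(4-methoxybenzyl)oxy]-2,6-dimethyloct-2-en-1-ol
Product: 15 1-({[(3S,6E)-8-chloro-3,7-dimethyloct-6-en-1-yl]oxy}methyl)-4-methoxybenzene, via allylic mesylate 14 (not isolated)
Conditions: MsCl, s-collidine, LiCl, DMF, 0 °C
Reagents that add atoms: lithium chloride, [Li+].[Cl-]
Why: Collington–Meyers chlorination again converts the primary allylic alcohol into the chloride by SN2 displacement of the mesylate, with retention of alkene position and geometry.

Step 9
Reactants: 15 (3S,6E)-allylic chloride PMB ether; 16 3-methylbutanal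
Product: 18 (4RS,6E,10S)-12-[(4-methoxybenzyl)oxy]-2,6,10-trimethyldodec-6-en-4-ol, via allylbarium chloride 17 (not isolated)
Conditions: BaI2 + LiC12H10 (lithium biphenylide, 2 equiv), THF, rt (gives finely divided zerovalent barium); 15, −78 °C, 30 min; then 16 (1.5 equiv), −78 °C, 30 min; aq. NH4Cl
Reagents that add atoms: none
Why: In this Yamamoto-type carbonyl allylation the allylbarium reagent is configurationally stable at −78 °C and attacks the aldehyde through its unsubstituted CH2 terminus, giving the linear homoallylic alcohol with the E alkene retained; the new carbinol centre forms unselectively and is oxidised away in step 15.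

Step 10
Reactants: 18 (4RS,6E,10S)-12-[(4-methoxybenzyl)oxy]-2,6,10-trimethyldodec-6-en-4-ol
Product: 19 tert-butyl({(4RS,6E,10S)-12-[(4-methoxybenzyl)oxy]-2,6,10-trimethyldodec-6-en-4-yl}oxy)dimethylsilane
Conditions: TBSCl, imidazole, DMAP (cat.), DMF, rt
Reagents that add atoms: tert-butyldimethylsilyl chloride, CC(C)(C)[Si](C)(C)Cl
Why: Standard imidazole-promoted silylation masks the secondary carbinol so that it neither consumes the second allylbarium reagent nor is oxidised in step 12.

Step 11
Reactants: 19 TBS/PMB-protected diol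
Product: 20 (3S,6E,9RS)-9-[(tert-butyldimethylsilyl)oxy]-3,7,11-trimethyldodec-6-en-1-ol
Conditions: DDQ, CH2Cl2/aq. NaH2PO4–Na2HPO4 buffer (pH 7), 0 °C to rt
Reagents that add atoms: none
Why: Oxidative PMB cleavage (benzylic hydride abstraction by DDQ, then hydrolysis of the oxocarbenium ion) frees the primary alcohol while the silyl ether and the trisubstituted alkene are inert; it is done before the furan enters the molecule.

Step 12
Reactants: 20 (3S,6E,9RS)-9-[(tert-butyldimethylsilyl)oxy]-3,7,11-trimethyldodec-6-en-1-ol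
Product: 21 (3S,6E,9RS)-9-[(tert-butyldimethylsilyl)oxy]-3,7,11-trimethyldodec-6-enal
Conditions: Dess–Martin periodinane, pyridine, CH2Cl2, 0 °C to rt
Reagents that add atoms: none
Why: Dess–Martin oxidation gives the aldehyde without over-oxidation, and the methyl-bearing stereocentre is β to the carbonyl, so it cannot epimerise.

Step 13
Reactants: 10 3-[(3E)-5-chloro-4-methylpent-3-en-1-yl]furan; 21 (3S,6E,9RS)-silyloxy aldehyde
Product: 23 (3E,6RS,8S,11E,14RS)-14-[(tert-butyldimethylsilyl)oxy]-1-(furan-3-yl)-4,8,12,16-tetramethylheptadeca-3,11-dien-6-ol, via allylbarium chloride 22 (not isolated)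
Conditions: BaI2 + LiC12H10 (2 equiv), THF, rt; 10 (1.5 equiv), −78 °C, 30 min; then 21, −78 °C, 30 min; aq. NH4Cl
Reagents that add atoms: none
Why: This key carbonyl allylation (Yamamoto allylbarium addition) forms the C5–C6 bond by attack of the CH2 terminus with the C3=C4 E geometry retained, and the furan, silyl ether and second alkene are inert at −78 °C; the new C6 carbinol is an epimer mixture that is erased in step 15.

Step 14
Reactants: 23 silyl-protected homoallylic alcohol
Product: 24 (3E,6RS,8S,11E,14RS)-1-(furan-3-yl)-4,8,12,16-tetramethylheptadeca-3,11-diene-6,14-diol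
Conditions: Bu4NF, THF, rt
Reagents that add atoms: none
Why: Fluoride-mediated desilylation is carried out while no ketone is present, so the basic fluoride cannot isomerise an enone.

Step 15
Reactants: 24 (3E,6RS,8S,11E,14RS)-6,14-diol
Product: 25 idiadione, (3E,8S,11E)-1-(furan-3-yl)-4,8,12,16-tetramethylheptadeca-3,11-diene-6,14-dione
Conditions: Dess–Martin periodinane (3 equiv), pyridine, CH2Cl2, 0 °C, 1 h; cold aq. Na2S2O3/NaHCO3 work-up, quick chromatography on neutral silica
Reagents that add atoms: none
Why: The double Dess–Martin oxidation runs under buffered, non-basic conditions that leave both β,γ-enones unconjugated, all four diol epimers converge on one diketone, and C8 (β to the C6 carbonyl) keeps its S configuration.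

## Compound list

1 | 3-bromofuran | Brc1ccoc1 | starting material
2 | oxetane | C1COC1 | starting material
3 | furan-3-yllithium | [Li]c1ccoc1 | intermediate
4 | 3-(furan-3-yl)propan-1-ol | OCCCc1ccoc1 | intermediate
5 | 3-(furan-3-yl)propanal | O=CCCc1ccoc1 | intermediate
6 | ethyl 2-(triphenylphosphoranylidene)propanoate | CCOC(=O)C(C)=P(c1ccccc1)(c1ccccc1)c1ccccc1 | starting material
7 | ethyl (2E)-5-(furan-3-yl)-2-methylpent-2-enoate | CCOC(=O)/C(C)=C/CCc1ccoc1 | intermediate
8 | (2E)-5-(furan-3-yl)-2-methylpent-2-en-1-ol | OC/C(C)=C/CCc1ccoc1 | intermediate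
9 | (2E)-5-(furan-3-yl)-2-methylpent-2-en-1-yl methanesulfonate | CS(=O)(=O)OC/C(C)=C/CCc1ccoc1 | intermediate
10 | 3-[(3E)-5-chloro-4-methylpent-3-en-1-yl]furan | ClC/C(C)=C/CCc1ccoc1 | intermediate
11 | (S)-citronellol, (3S)-3,7-dimethyloct-6-en-1-ol | CC(C)=CCC[C@H](C)CCO | starting material
12 | 1-({[(3S)-3,7-dimethyloct-6-en-1-yl]oxy}methyl)-4-methoxybenzene | CC(C)=CCC[C@H](C)CCOCc1ccc(OC)cc1 | intermediate
13 | (2E,6S)-8-[(4-methoxybenzyl)oxy]-2,6-dimethyloct-2-en-1-ol | OC/C(C)=C/CC[C@H](C)CCOCc1ccc(OC)cc1 | intermediate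
14 | (2E,6S)-8-[(4-methoxybenzyl)oxy]-2,6-dimethyloct-2-en-1-yl methanesulfonate | CS(=O)(=O)OC/C(C)=C/CC[C@H](C)CCOCc1ccc(OC)cc1 | intermediate
15 | 1-({[(3S,6E)-8-chloro-3,7-dimethyloct-6-en-1-yl]oxy}methyl)-4-methoxybenzene | ClC/C(C)=C/CC[C@H](C)CCOCc1ccc(OC)cc1 | intermediate
16 | 3-methylbutanal | CC(C)CC=O | starting material
17 | {(2E,6S)-8-[(4-methoxybenzyl)oxy]-2,6-dimethyloct-2-en-1-yl}barium chloride | Cl[Ba]C/C(C)=C/CC[C@H](C)CCOCc1ccc(OC)cc1 | intermediate
18 | (4RS,6E,10S)-12-[(4-methoxybenzyl)oxy]-2,6,10-trimethyldodec-6-en-4-ol | CC(C)CC(O)C/C(C)=C/CC[C@H](C)CCOCc1ccc(OC)cc1 | intermediate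
19 | tert-butyl({(4RS,6E,10S)-12-[(4-methoxybenzyl)oxy]-2,6,10-trimethyldodec-6-en-4-yl}oxy)dimethylsilane | CC(C)CC(O[Si](C)(C)C(C)(C)C)C/C(C)=C/CC[C@H](C)CCOCc1ccc(OC)cc1 | intermediate
20 | (3S,6E,9RS)-9-[(tert-butyldimethylsilyl)oxy]-3,7,11-trimethyldodec-6-en-1-ol | CC(C)CC(O[Si](C)(C)C(C)(C)C)C/C(C)=C/CC[C@H](C)CCO | intermediate
21 | (3S,6E,9RS)-9-[(tert-butyldimethylsilyl)oxy]-3,7,11-trimethyldodec-6-enal | CC(C)CC(O[Si](C)(C)C(C)(C)C)C/C(C)=C/CC[C@H](C)CC=O | intermediate
22 | [(2E)-5-(furan-3-yl)-2-methylpent-2-en-1-yl]barium chloride | Cl[Ba]C/C(C)=C/CCc1ccoc1 | intermediate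
23 | (3E,6RS,8S,11E,14RS)-14-[(tert-butyldimethylsilyl)oxy]-1-(furan-3-yl)-4,8,12,16-tetramethylheptadeca-3,11-dien-6-ol | CC(C)CC(O[Si](C)(C)C(C)(C)C)C/C(C)=C/CC[C@H](C)CC(O)C/C(C)=C/CCc1ccoc1 | intermediate
24 | (3E,6RS,8S,11E,14RS)-1-(furan-3-yl)-4,8,12,16-tetramethylheptadeca-3,11-diene-6,14-diol | CC(C)CC(O)C/C(C)=C/CC[C@H](C)CC(O)C/C(C)=C/CCc1ccoc1 | intermediate
25 | idiadione, (3E,8S,11E)-1-(furan-3-yl)-4,8,12,16-tetramethylheptadeca-3,11-diene-6,14-dione | C/C(=C\CC[C@H](C)CC(=O)C/C(C)=C/CCc1ccoc1)CC(=O)CC(C)C | target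

## Step count and risks

Total step count: 15. Longest linear sequence: 10 steps (11 → 25 through steps 6–15); the furan branch (steps 1–5) joins at step 13.

Steps most likely to fail:

**Step 9 (first allylbarium addition).** The risks are attack through the substituted terminus (branched alcohol), Wurtz coupling of the chloride, or poorly active barium. The fallback replaces carbonyl allylation by acyl-anion alkylation and sets out from 15. 3-Methylbutanal 16 is condensed with propane-1,3-dithiol (BF3·OEt2, CH2Cl2) to 2-(2-methylpropyl)-1,3-dithiane F1. F1 is lithiated (n-BuLi, THF, −30 °C) and alkylated with 15 by direct SN2 displacement to give the dithiane-masked ketone F2. Iodomethane and CaCO3 in aqueous MeCN unmask it to the β,γ-unsaturated ketone F3. NaBH4 in MeOH at 0 °C reduces F3, and the route is rejoined at 18.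

**Step 13 (key allylbarium addition).** The risks are the same, now with two advanced fragments. The fallback builds the C3=C4 alkene by alkyne carbometalation and cross-coupling, and sets out from 21. Barbier propargylation (propargyl bromide, Zn dust, THF/aq. NH4Cl) gives the homopropargylic alcohol F4. Zirconium-catalysed carboalumination (Me3Al, Cp2ZrCl2, CH2Cl2) followed by iodine gives the (E)-vinyl iodide F5, its geometry fixed by syn addition. Separately, furan-3-carbaldehyde and Ph3P=CH2 give 3-ethenylfuran F6, which 9-BBN-H hydroborates to the B-alkyl borane F7. B-alkyl Suzuki–Miyaura coupling of F7 with F5 (PdCl2(dppf), AsPh3, Cs2CO3, DMF/THF/H2O, rt) proceeds with retention of alkene geometry and comes back to the route at 23.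

**Step 15 (double oxidation).** The risk is isomerisation of one or both β,γ-enones into conjugation while two ketones are generated at once. The fallback unveils the carbonyls one at a time and sets out from 23. Swern oxidation ((COCl)2, DMSO, Et3N, CH2Cl2, −78 °C) of the free C6 carbinol gives the mono-ketone silyl ether F8. HF·pyridine in THF/pyridine at 0 °C (no basic fluoride once an enone is present) removes the silyl group to give the hydroxy ketone F9. A second single Swern oxidation comes back to the route at 25.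

## Further compounds

F1 | step 9 | 2-(2-methylpropyl)-1,3-dithiane | CC(C)CC1SCCCS1
F2 | step 9 | 2-{(2E,6S)-8-[(4-methoxybenzyl)oxy]-2,6-dimethyloct-2-en-1-yl}-2-(2-methylpropyl)-1,3-dithiane | CC(C)CC1(C/C(C)=C/CC[C@H](C)CCOCc2ccc(OC)cc2)SCCCS1
F3 | step 9 | (6E,10S)-12-[(4-methoxybenzyl)oxy]-2,6,10-trimethyldodec-6-en-4-one | CC(C)CC(=O)C/C(C)=C/CC[C@H](C)CCOCc1ccc(OC)cc1
F4 | step 13 | (4RS,6S,9E,12RS)-12-[(tert-butyldimethylsilyl)oxy]-6,10,14-trimethylpentadec-9-en-1-yn-4-ol | CC(C)CC(O[Si](C)(C)C(C)(C)C)C/C(C)=C/CC[C@H](C)CC(O)CC#C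
F5 | step 13 | (1E,4RS,6S,9E,12RS)-12-[(tert-butyldimethylsilyl)oxy]-1-iodo-2,6,10,14-tetramethylpentadeca-1,9-dien-4-ol | CC(C)CC(O[Si](C)(C)C(C)(C)C)C/C(C)=C/CC[C@H](C)CC(O)C/C(C)=C/I
F6 | step 13 | 3-ethenylfuran | C=Cc1ccoc1
F7 | step 13 | 9-[2-(furan-3-yl)ethyl]-9-borabicyclo[3.3.1]nonane | C1CC2CCCC(C1)B2CCc1ccoc1
F8 | step 15 | (3E,8S,11E,14RS)-14-[(tert-butyldimethylsilyl)oxy]-1-(furan-3-yl)-4,8,12,16-tetramethylheptadeca-3,11-dien-6-one | CC(C)CC(O[Si](C)(C)C(C)(C)C)C/C(C)=C/CC[C@H](C)CC(=O)C/C(C)=C/CCc1ccoc1
F9 | step 15 | (3E,8S,11E,14RS)-1-(furan-3-yl)-14-hydroxy-4,8,12,16-tetramethylheptadeca-3,11-dien-6-one | CC(C)CC(O)C/C(C)=C/CC[C@H](C)CC(=O)C/C(C)=C/CCc1ccoc1
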